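**Plan**

- Target numbering (indane): C1 carries the carbinol carbon Cα, C2 the 3,5-dihydroxyphenyl ring, C3 the 4-hydroxyphenyl ring; ring A is C3a–C7a with OH on C4 and C6.
- Retrosynthetic cuts, in order: Cα–OH back to the aryl ketone; the C2–aryl bond (conjugate arylation of a 3-acyl-1H-indene); the C1=C2 unsaturation back to an indane; C1–C7a (ketone enolate plus aryl bromide, the ring closure); C3–C3a (arene opening of a cyclopropyl ketone); the cyclopropane CH2 and the chalcone C=C.
- Forward: ring A is bought with its bromine in place; chalcone, cyclopropyl ketone and 4,4-diarylbutanone follow in three steps; the five-membered ring closes at C1–C7a; dehydrogenation, aryl addition at C2, ketone reduction and debenzylation finish the route.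
- Enabling feature: Cα is bonded directly to C1, so with Cα as a ketone C1 is the only enolisable carbon; C7a is meta to both ring-A oxygens, out of reach of any Friedel–Crafts closure but addressable through a C–Br bond.
- Stereochemistry: once C1=C2 is in place, C3–H is an indene C–H and racemises through the indenide; one rhodium-catalysed arylation under dynamic kinetic resolution sets C3 and C2, base equilibration sets C1 (all-trans), and a CBS reduction sets Cα.

Key step: step 4

Assumption: the sense of induction of the chiral diene in step 6 is assigned by analogy with cyclic enones; if the first run shows the opposite sense, the (1S,4S) ligand is used and nothing else changes.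

**Route**

Step 1
Reactants: 1 1-[4-(benzyloxy)phenyl]ethan-1-one; 2 4-(benzyloxy)benzaldehyde
Product: 3 (E)-1,3-bis[4-(benzyloxy)phenyl]prop-2-en-1-one
Conditions: NaOH (aq), EtOH, 20 °C
Reagents that add atoms: none
Why: Claisen–Schmidt aldol condensation of a methyl aryl ketone with a non-enolisable aldehyde should give the (E)-chalcone.

Step 2
Reactants: 3 (E)-1,3-bis[4-(benzyloxy)phenyl]prop-2-en-1-one
Product: 4 rac-[(1R,2R)-2-[4-(benzyloxy)phenyl]cyclopropyl][4-(benzyloxy)phenyl]methanone
Conditions: Me3S(O)I, NaH, DMSO, 20 °C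
Reagents that add atoms: trimethylsulfoxonium iodide, C[S+](C)(C)=O.[I-]
Why: Corey–Chaykovsky cyclopropanation (conjugate addition of the sulfoxonium ylide, then 3-exo-tet closure) should give the trans donor–acceptor cyclopropane; its stereocentres are not carried forward.

Step 3
Reactants: 4 rac-[(1R,2R)-2-[4-(benzyloxy)phenyl]cyclopropyl][4-(benzyloxy)phenyl]methanone; 5 1,3-bis(benzyloxy)-5-bromobenzene
Product: 6 rac-4-[2,4-bis(benzyloxy)-6-bromophenyl]-1,4-bis[4-(benzyloxy)phenyl]butan-1-one
Conditions: Sc(OTf)3 (10 mol %), (CF3)2CHOH, 40 °C; bromoarene in threefold excess, surplus recovered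
Reagents that add atoms: none
Why: Homo-conjugate Friedel–Crafts ring opening of a donor–acceptor cyclopropane, an addition in which the two partners combine without loss of any atom: the Lewis acid polarises the bond between the 4-benzyloxyphenyl-bearing carbon and the acyl-bearing carbon, and the bromoarene should attack the benzylic carbon through its position ortho to Br and para to a benzyloxy group, the site where 1-bromo-3,5-dialkoxybenzenes are formylated and halogenated.

Step 4
Reactants: 6 rac-4-[2,4-bis(benzyloxy)-6-bromophenyl]-1,4-bis[4-(benzyloxy)phenyl]butan-1-one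
Product: 7 [4,6-bis(benzyloxy)-3-[4-(benzyloxy)phenyl]-2,3-dihydro-1H-inden-1-yl][4-(benzyloxy)phenyl]methanone (racemic 1,3-cis/1,3-trans mixture)
Conditions: Pd(OAc)2 (5 mol %), P(t-Bu)3·HBF4 (10 mol %), NaOt-Bu (2.5 equiv), toluene, 70 °C
Reagents that add atoms: none
Why: Zerovalent palladium inserts into the C7a–Br bond of ring A, NaOt-Bu forms the sodium enolate at the only enolisable carbon (the future C1), transmetallation gives a C-bound arylpalladium enolate, and reductive elimination forms the C1–C7a bond. The closest known reaction type is the Buchwald–Hartwig–Miura palladium-catalysed α-arylation of ketones in its intramolecular form, which is established for benzo-fused five-membered carbocycles. The five-membered ring closes by C(sp2)–C(sp3) reductive elimination from a six-membered palladacycle, the enolate double bond lying outside the ring being formed (5-enolexo closure). C1 is created α to the ketone as an epimerisable centre, so 7 should form as a cis/trans mixture relative to C3; no control is needed because this centre is flattened in step 5 and re-set under thermodynamic control in step 6. The selectivity that matters is positional: C7a is meta to both ring-A oxygens and cannot be reached by electrophilic substitution, so the bromine carried in from 5 alone dictates the site, and the ketone offers a single α-methylene. Enolate capture must outrun C–H arylation of the neighbouring 4-benzyloxyphenyl ring (fluorene formation), which the alkoxide base and moderate temperature should secure, and the product is held as its enolate, which prevents a second arylation.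

Step 5
Reactants: 7 [4,6-bis(benzyloxy)-3-[4-(benzyloxy)phenyl]-2,3-dihydro-1H-inden-1-yl][4-(benzyloxy)phenyl]methanone
Product: 9 [5,7-bis(benzyloxy)-1-[4-(benzyloxy)phenyl]-1H-inden-3-yl][4-(benzyloxy)phenyl]methanone (racemic), via 1H-inden-1-yl ketone 8 (not isolated)
Conditions: DDQ (1.1 equiv), 1,4-dioxane, 20 °C; then Et3N (0.2 equiv)
Reagents that add atoms: none
Why: DDQ dehydrogenation of an electron-rich indane: hydride abstraction from the doubly benzylic C3–H (stabilised by three ortho/para benzyloxy groups) and proton loss from C2 should give indene 8, which the amine moves by 1,3-prototropy into the conjugated enone 9.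

Step 6
Reactants: 9 [5,7-bis(benzyloxy)-1-[4-(benzyloxy)phenyl]-1H-inden-3-yl][4-(benzyloxy)phenyl]methanone; 10 [3,5-bis(benzyloxy)phenyl]boronic acid
Product: 12 [(1R,2S,3R)-4,6-bis(benzyloxy)-3-[4-(benzyloxy)phenyl]-2-[3,5-bis(benzyloxy)phenyl]-2,3-dihydro-1H-inden-1-yl][4-(benzyloxy)phenyl]methanone, via C1-epimeric ketone 11 (not isolated)
Conditions: [RhCl(C2H4)2]2 (2.5 mol %), (1R,4R)-2,5-diphenylbicyclo[2.2.2]octa-2,5-diene (5.5 mol %), KOH (0.3 equiv), 1,4-dioxane/H2O 10:1, 40 °C, argon, boronic acid in twofold excess; then DBU (0.2 equiv), 20 °C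
Reagents that add atoms: none
Why: Proposed new method: in 9 the C3–H (target numbering) is both benzhydrylic and the sp3 position of a 3-acyl-1H-indene, so catalytic hydroxide should deprotonate it reversibly to an achiral indenide/dienolate and interconvert the enantiomers of 9 faster than C–C bond formation; the aryl species of monovalent rhodium bearing the chiral diene adds to C2 of the enone anti to the C3 aryl group, and only for one enantiomer of 9 does this substrate-preferred face coincide with the ligand-preferred face, so the racemate should drain through that enantiomer (dynamic kinetic resolution) and set C3 (R) and C2 (S); protonation of the rhodium enolate gives C1 partly as the 1,2-cis ketone 11, which the base present (completed by DBU) epimerises to the all-trans ketone 12, fixing C1 (R) thermodynamically; the closest known reaction type is the Hayashi–Miyaura rhodium-catalysed asymmetric 1,4-addition of arylboronic acids to cyclic enones with its trans-directing effect of a substituent next to the β-carbon, and what is new is coupling it to in situ racemisation through an indenide on a 3-acylindene acceptor.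

Step 7
Reactants: 12 [(1R,2S,3R)-4,6-bis(benzyloxy)-3-[4-(benzyloxy)phenyl]-2-[3,5-bis(benzyloxy)phenyl]-2,3-dihydro-1H-inden-1-yl][4-(benzyloxy)phenyl]methanone
Product: 13 (R)-[(1R,2S,3R)-4,6-bis(benzyloxy)-3-[4-(benzyloxy)phenyl]-2-[3,5-bis(benzyloxy)phenyl]-2,3-dihydro-1H-inden-1-yl][4-(benzyloxy)phenyl]methanol
Conditions: 2-methyl-CBS-oxazaborolidine (0.5 equiv, enantiomer as required for the (R) carbinol), BH3·SMe2 (1.2 equiv), THF, −20 to 0 °C
Reagents that add atoms: none
Why: Corey–Bakshi–Shibata reduction with the aryl group as the large substituent should, by the choice of catalyst enantiomer, deliver hydride to the face giving the (R) carbinol, the same sense as Felkin–Anh attack anti to the C7a aryl carbon on C1 (matched case), under non-basic conditions that leave C1 untouched.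

Step 8
Reactants: 13 (R)-[(1R,2S,3R)-4,6-bis(benzyloxy)-3-[4-(benzyloxy)phenyl]-2-[3,5-bis(benzyloxy)phenyl]-2,3-dihydro-1H-inden-1-yl][4-(benzyloxy)phenyl]methanol
Product: 14 (1R,2S,3R)-2-(3,5-dihydroxyphenyl)-1-[(R)-hydroxy(4-hydroxyphenyl)methyl]-3-(4-hydroxyphenyl)-2,3-dihydro-1H-indene-4,6-diol
Conditions: H2 (1 atm), Pd/C (10 wt %), EtOAc/MeOH 1:1, 20 °C, stopped at complete debenzylation
Reagents that add atoms: none
Why: Neutral hydrogenolysis should cleave the six aryl benzyl ethers much faster than the secondary benzylic C–OH bond and touches no stereocentre; acid is excluded because the para-hydroxybenzylic carbinol ionises easily.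

**Compound list**

1 | 1-[4-(benzyloxy)phenyl]ethan-1-one | CC(=O)c1ccc(OCc2ccccc2)cc1 | starting material
2 | 4-(benzyloxy)benzaldehyde | O=Cc1ccc(OCc2ccccc2)cc1 | starting material
3 | (E)-1,3-bis[4-(benzyloxy)phenyl]prop-2-en-1-one | O=C(/C=C/c1ccc(OCc2ccccc2)cc1)c1ccc(OCc2ccccc2)cc1 | intermediate
4 | rac-[(1R,2R)-2-[4-(benzyloxy)phenyl]cyclopropyl][4-(benzyloxy)phenyl]methanone (trans; one enantiomer drawn) | O=C([C@@H]1C[C@H]1c1ccc(OCc2ccccc2)cc1)c1ccc(OCc2ccccc2)cc1 | intermediate
5 | 1,3-bis(benzyloxy)-5-bromobenzene | Brc1cc(OCc2ccccc2)cc(OCc2ccccc2)c1 | starting material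
6 | rac-4-[2,4-bis(benzyloxy)-6-bromophenyl]-1,4-bis[4-(benzyloxy)phenyl]butan-1-one (racemic, drawn without configuration) | O=C(CCC(c1ccc(OCc2ccccc2)cc1)c1c(Br)cc(OCc2ccccc2)cc1OCc1ccccc1)c1ccc(OCc2ccccc2)cc1 | intermediate
7 | [4,6-bis(benzyloxy)-3-[4-(benzyloxy)phenyl]-2,3-dihydro-1H-inden-1-yl][4-(benzyloxy)phenyl]methanone (racemic cis/trans mixture, drawn without configuration) | O=C(C1CC(c2ccc(OCc3ccccc3)cc2)c2c(OCc3ccccc3)cc(OCc3ccccc3)cc21)c1ccc(OCc2ccccc2)cc1 | intermediate
8 | [4,6-bis(benzyloxy)-3-[4-(benzyloxy)phenyl]-1H-inden-1-yl][4-(benzyloxy)phenyl]methanone (racemic, drawn without configuration) | O=C(C1C=C(c2ccc(OCc3ccccc3)cc2)c2c(OCc3ccccc3)cc(OCc3ccccc3)cc21)c1ccc(OCc2ccccc2)cc1 | intermediate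
9 | [5,7-bis(benzyloxy)-1-[4-(benzyloxy)phenyl]-1H-inden-3-yl][4-(benzyloxy)phenyl]methanone (racemic, stereolabile, drawn without configuration) | O=C(C1=CC(c2ccc(OCc3ccccc3)cc2)c2c(OCc3ccccc3)cc(OCc3ccccc3)cc21)c1ccc(OCc2ccccc2)cc1 | intermediate
10 | [3,5-bis(benzyloxy)phenyl]boronic acid | OB(O)c1cc(OCc2ccccc2)cc(OCc2ccccc2)c1 | starting material
11 | [(1S,2S,3R)-4,6-bis(benzyloxy)-3-[4-(benzyloxy)phenyl]-2-[3,5-bis(benzyloxy)phenyl]-2,3-dihydro-1H-inden-1-yl][4-(benzyloxy)phenyl]methanone | C(c1ccccc1)Oc1ccc([C@@H]2c3c(OCc4ccccc4)cc(OCc4ccccc4)cc3[C@@H](C(=O)c3ccc(OCc4ccccc4)cc3)[C@H]2c2cc(OCc3ccccc3)cc(OCc3ccccc3)c2)cc1 | intermediate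
12 | [(1R,2S,3R)-4,6-bis(benzyloxy)-3-[4-(benzyloxy)phenyl]-2-[3,5-bis(benzyloxy)phenyl]-2,3-dihydro-1H-inden-1-yl][4-(benzyloxy)phenyl]methanone | C(c1ccccc1)Oc1ccc([C@@H]2c3c(OCc4ccccc4)cc(OCc4ccccc4)cc3[C@H](C(=O)c3ccc(OCc4ccccc4)cc3)[C@H]2c2cc(OCc3ccccc3)cc(OCc3ccccc3)c2)cc1 | intermediate
13 | (R)-[(1R,2S,3R)-4,6-bis(benzyloxy)-3-[4-(benzyloxy)phenyl]-2-[3,5-bis(benzyloxy)phenyl]-2,3-dihydro-1H-inden-1-yl][4-(benzyloxy)phenyl]methanol | C(c1ccccc1)Oc1ccc([C@@H]2c3c(OCc4ccccc4)cc(OCc4ccccc4)cc3[C@H]([C@@H](O)c3ccc(OCc4ccccc4)cc3)[C@H]2c2cc(OCc3ccccc3)cc(OCc3ccccc3)c2)cc1 | intermediate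
14 | (1R,2S,3R)-2-(3,5-dihydroxyphenyl)-1-[(R)-hydroxy(4-hydroxyphenyl)methyl]-3-(4-hydroxyphenyl)-2,3-dihydro-1H-indene-4,6-diol | Oc1ccc([C@@H]2c3c(O)cc(O)cc3[C@H]([C@@H](O)c3ccc(O)cc3)[C@H]2c2cc(O)cc(O)c2)cc1 | target

**Summary**

Total step count: 8. Longest linear sequence: 8 steps (1 or 2 to 14).

**Steps most likely to fail**

Step 6 (proposed new method). Racemisation of 9 may be slower than the addition, the aryl transfer to the α-substituted enone may be sluggish so that protodeboronation wins, or the indenide may be diverted by oxidation; the result would be partial resolution or low conversion. The fallback sets out from 9 and comes back at 12. The same 1,4-addition is run without asymmetric induction using [Rh(OH)(cod)]2 and 10 in dioxane/water, followed by DBU, to give the racemic all-trans ketone, that is 12 together with its mirror image, the (1S,2R,3S)-configured ketone F1. The enantiomers are then separated by preparative chromatography on a chiral stationary phase with a neutral eluent, which leaves the epimerisable C1 untouched, and 12 re-enters at step 7.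

Step 3. The benzylic cation may attack the ring carbon between the two benzyloxy groups of 5, the more electron-rich product may be alkylated again, or the acidic medium may strip benzyl groups. The fallback sets out from 5 and comes back at 6; it fixes the ring-A substitution before the benzylic carbon is built and attaches both aryl groups of the chain by carbonyl additions. Vilsmeier–Haack formylation of 5 (POCl3, DMF) ortho to bromine should give 2,4-bis(benzyloxy)-6-bromobenzaldehyde F2, purified by crystallisation. Addition of 4-(benzyloxy)phenylmagnesium bromide gives the benzhydrol [2,4-bis(benzyloxy)-6-bromophenyl][4-(benzyloxy)phenyl]methanol F3. Hosomi–Sakurai-type allylation of the stabilised benzhydryl cation (allyltrimethylsilane, BF3·OEt2, CH2Cl2, −78 °C) gives 1,5-bis(benzyloxy)-3-bromo-2-[1-[4-(benzyloxy)phenyl]but-3-en-1-yl]benzene F4, whose terminal alkene carbon is the future carbonyl carbon of 6. Hydroboration with 9-borabicyclo[3.3.1]nonane gives the B-alkyl borane 9-[4-[2,4-bis(benzyloxy)-6-bromophenyl]-4-[4-(benzyloxy)phenyl]butyl]-9-borabicyclo[3.3.1]nonane F5, which NaOH/H2O2 oxidises to the primary alcohol 4-[2,4-bis(benzyloxy)-6-bromophenyl]-4-[4-(benzyloxy)phenyl]butan-1-ol F6. Dess–Martin oxidation gives the aldehyde 4-[2,4-bis(benzyloxy)-6-bromophenyl]-4-[4-(benzyloxy)phenyl]butanal F7. A second addition of 4-(benzyloxy)phenylmagnesium bromide (THF, −78 °C, the aryl bromide being inert to the Grignard reagent) gives the secondary alcohol 4-[2,4-bis(benzyloxy)-6-bromophenyl]-1,4-bis[4-(benzyloxy)phenyl]butan-1-ol F8, and a second Dess–Martin oxidation then gives 6.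

Step 8. Once the para-phenol is liberated, the benzylic C–O bond of the carbinol may be hydrogenolysed, or traces of acid may ionise the carbinol. The fallback sets out from 12 and comes back at 14; it inverts the order of the last two operations. Hydrogenolysis of 12 (H2, Pd/C, EtOAc/MeOH) gives the hexahydroxy ketone [(1R,2S,3R)-2-(3,5-dihydroxyphenyl)-4,6-dihydroxy-3-(4-hydroxyphenyl)-2,3-dihydro-1H-inden-1-yl](4-hydroxyphenyl)methanone F9, so no benzylic C–O bond is present during hydrogenation. Reduction of F9 with NaBH4 in MeOH at −20 °C then gives 14, the (R) carbinol being the Felkin–Anh product (hydride anti to the C7a aryl carbon).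

**Further compounds**

F1 | step 6 | [(1S,2R,3S)-4,6-bis(benzyloxy)-3-[4-(benzyloxy)phenyl]-2-[3,5-bis(benzyloxy)phenyl]-2,3-dihydro-1H-inden-1-yl][4-(benzyloxy)phenyl]methanone | C(c1ccccc1)Oc1ccc([C@H]2c3c(OCc4ccccc4)cc(OCc4ccccc4)cc3[C@@H](C(=O)c3ccc(OCc4ccccc4)cc3)[C@@H]2c2cc(OCc3ccccc3)cc(OCc3ccccc3)c2)cc1
F2 | step 3 | 2,4-bis(benzyloxy)-6-bromobenzaldehyde | O=Cc1c(Br)cc(OCc2ccccc2)cc1OCc1ccccc1
F3 | step 3 | rac-[2,4-bis(benzyloxy)-6-bromophenyl][4-(benzyloxy)phenyl]methanol | OC(c1ccc(OCc2ccccc2)cc1)c1c(Br)cc(OCc2ccccc2)cc1OCc1ccccc1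
F4 | step 3 | rac-1,5-bis(benzyloxy)-3-bromo-2-[1-[4-(benzyloxy)phenyl]but-3-en-1-yl]benzene | C=CCC(c1ccc(OCc2ccccc2)cc1)c1c(Br)cc(OCc2ccccc2)cc1OCc1ccccc1
F5 | step 3 | rac-9-[4-[2,4-bis(benzyloxy)-6-bromophenyl]-4-[4-(benzyloxy)phenyl]butyl]-9-borabicyclo[3.3.1]nonane | C(CCC(c1ccc(OCc2ccccc2)cc1)c1c(Br)cc(OCc2ccccc2)cc1OCc1ccccc1)B1C2CCCC1CCC2
F6 | step 3 | rac-4-[2,4-bis(benzyloxy)-6-bromophenyl]-4-[4-(benzyloxy)phenyl]butan-1-ol | OCCCC(c1ccc(OCc2ccccc2)cc1)c1c(Br)cc(OCc2ccccc2)cc1OCc1ccccc1
F7 | step 3 | rac-4-[2,4-bis(benzyloxy)-6-bromophenyl]-4-[4-(benzyloxy)phenyl]butanal | O=CCCC(c1ccc(OCc2ccccc2)cc1)c1c(Br)cc(OCc2ccccc2)cc1OCc1ccccc1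
F8 | step 3 | 4-[2,4-bis(benzyloxy)-6-bromophenyl]-1,4-bis[4-(benzyloxy)phenyl]butan-1-ol (mixture of diastereomers, drawn without configuration) | OC(CCC(c1ccc(OCc2ccccc2)cc1)c1c(Br)cc(OCc2ccccc2)cc1OCc1ccccc1)c1ccc(OCc2ccccc2)cc1
F9 | step 8 | [(1R,2S,3R)-2-(3,5-dihydroxyphenyl)-4,6-dihydroxy-3-(4-hydroxyphenyl)-2,3-dihydro-1H-inden-1-yl](4-hydroxyphenyl)methanone | Oc1ccc([C@@H]2c3c(O)cc(O)cc3[C@H](C(=O)c3ccc(O)cc3)[C@H]2c2cc(O)cc(O)c2)cc1
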